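**Retrosynthetic overview**
1. Target 30 ⇐ MnO2 oxidation of the C-14 allylic alcohol after desilylation of 28, which comes from Steglich esterification of bicyclic diol 23 with protected 4-hydroxybenzoic acid 26.
2. Seven-membered ring (formed second) ⇐ ring-closing metathesis of diene 22 across C-8=C-9; the trans ring fusion is carried by the trans side chains on the cyclopentane.
3. Key C-6–C-7 bond ⇐ intermolecular, chelation-controlled Barbier carbonyl allylation of β-hydroxy aldehyde 18 with allyl bromide 21 (sets C-6).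
4. 18 ⇐ isopropyl addition to cyclopentanone 12 (sets C-4); C-5 of 12 comes from a catalyst-controlled dynamic kinetic hydrogenation of β-keto ester 8.
5. Five-membered ring (formed first) ⇐ rhodium-carbene C–H insertion with retention at the stereocentre of (S)-citronellol 1 (sets quaternary C-1).

Assumption: the SMILES defines the (3R,3aS,4S,8aR) enantiomer (azulene numbering), and (S)-(−)-β-citronellol of ≥98% ee is the chirality source.

Labels C-1 to C-15 are daucane numbers: C-1 quaternary ring-fusion carbon (methyl C-15), C-2/C-3 ring CH2, C-4 carbinol carbon with isopropyl, C-5 ring-fusion CH, C-6 ester carbon, C-7 CH2, C-8 alkene carbon bearing C-14, C-9 alkene CH, C-10 CH2. TBS = tert-butyldimethylsilyl, TBDPS = tert-butyldiphenylsilyl. The route is a design from first principles and has not been run.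

**Route**

Step 1
Reactants: 1 (S)-(−)-β-citronellol, (3S)-3,7-dimethyloct-6-en-1-ol
Product: 2 tert-butyl{[(3S)-3,7-dimethyloct-6-en-1-yl]oxy}dimethylsilane
Conditions: TBSCl, imidazole, DMF, rt
Reagents that add atoms: tert-butyl(chloro)dimethylsilane, CC(C)(C)[Si](C)(C)Cl
Why: Standard silyl ether formation masks the primary alcohol (future C-9) for the ozonolysis and carbene steps and leaves the stereocentre (future C-1) untouched.

Step 2
Reactants: 2 tert-butyl{[(3S)-3,7-dimethyloct-6-en-1-yl]oxy}dimethylsilane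
Product: 4 (4S)-6-(TBS-oxy)-4-methylhexanal, via secondary ozonide 3 (not isolated)
Conditions: O3, CH2Cl2, −78 °C; then PPh3, −78 °C to rt
Reagents that add atoms: ozone, [O-][O+]=O
Why: Ozonolysis with reductive work-up cleaves the trisubstituted alkene to the aldehyde carbon that becomes C-4.

Step 3
Reactants: 4 (4S)-6-(TBS-oxy)-4-methylhexanal; 5 ethyl diazoacetate
Product: 6 ethyl (6S)-8-(TBS-oxy)-6-methyl-3-oxooctanoate
Conditions: SnCl2 (10 mol%), CH2Cl2, rt
Reagents that add atoms: none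
Why: Roskamp homologation (Lewis-acid-promoted addition of the diazo ester to the aldehyde, 1,2-hydride shift, loss of N2) gives the β-keto ester in one operation.

Step 4
Reactants: 6 ethyl (6S)-8-(TBS-oxy)-6-methyl-3-oxooctanoate
Product: 7 ethyl (6S)-8-(TBS-oxy)-2-diazo-6-methyl-3-oxooctanoate
Conditions: 4-acetamidobenzenesulfonyl azide, Et3N, MeCN, 0 °C to rt
Reagents that add atoms: 4-acetamidobenzenesulfonyl azide, CC(=O)Nc1ccc(cc1)S(=O)(=O)N=[N+]=[N-]
Why: Regitz diazo transfer to the doubly activated methylene of a β-keto ester is routine.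

Step 5
Reactants: 7 ethyl (6S)-8-(TBS-oxy)-2-diazo-6-methyl-3-oxooctanoate
Product: 8 ethyl (2R)-2-[2-(TBS-oxy)ethyl]-2-methyl-5-oxocyclopentane-1-carboxylate (epimers at ring C-1, partly enolised)
Conditions: Rh2(OAc)4 (1 mol%), CH2Cl2, rt
Reagents that add atoms: none
Why: Rhodium-carbene 1,5 C–H insertion (Taber-type cyclopentanone construction) goes into the only tertiary C–H bond and with retention, so the citronellol stereocentre becomes the quaternary C-1 (R).

Step 6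
Reactants: 8 ethyl (2R)-2-[2-(TBS-oxy)ethyl]-2-methyl-5-oxocyclopentane-1-carboxylate
Product: 9 ethyl (1R,2R,5R)-2-[2-(TBS-oxy)ethyl]-5-hydroxy-2-methylcyclopentane-1-carboxylate
Conditions: H2 (100 atm), RuCl2[(R)-BINAP] (1 mol%), CH2Cl2, 50 °C
Reagents that add atoms: none
Why: Noyori hydrogenation with dynamic kinetic resolution: the ester-bearing carbon epimerises through the enol while the catalyst reduces the ketone from one face and, as for cyclic β-keto esters in general, gives the trans hydroxy ester, which fixes the carbinol (R) and thereby C-5 with the ester cis to the ring methyl.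

Step 7
Reactants: 9 ethyl (1R,2R,5R)-2-[2-(TBS-oxy)ethyl]-5-hydroxy-2-methylcyclopentane-1-carboxylate
Product: 10 (1R,2S,3R)-3-[2-(TBS-oxy)ethyl]-2-(hydroxymethyl)-3-methylcyclopentan-1-ol
Conditions: LiAlH4, THF, 0 °C
Reagents that add atoms: none
Why: Hydride reduction of the ester gives the C-6 primary alcohol without touching the stereocentres or the silyl ether.

Step 8
Reactants: 10 (1R,2S,3R)-3-[2-(TBS-oxy)ethyl]-2-(hydroxymethyl)-3-methylcyclopentan-1-ol
Product: 11 (1R,2S,3R)-3-[2-(TBS-oxy)ethyl]-2-[(TBDPS-oxy)methyl]-3-methylcyclopentan-1-ol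
Conditions: TBDPSCl (1.05 equiv), imidazole, CH2Cl2, 0 °C
Reagents that add atoms: tert-butyl(chloro)diphenylsilane, CC(C)(C)[Si](Cl)(c1ccccc1)c1ccccc1
Why: Silylation takes the primary hydroxyl selectively over the ring secondary hydroxyl on steric grounds.

Step 9
Reactants: 11 (1R,2S,3R)-3-[2-(TBS-oxy)ethyl]-2-[(TBDPS-oxy)methyl]-3-methylcyclopentan-1-ol
Product: 12 (2S,3R)-3-[2-(TBS-oxy)ethyl]-2-[(TBDPS-oxy)methyl]-3-methylcyclopentan-1-one
Conditions: Dess–Martin periodinane, CH2Cl2, 0 °C to rt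
Reagents that add atoms: none
Why: Neutral Dess–Martin oxidation gives the C-4 ketone without epimerising the adjacent C-5 or eliminating the β-silyloxy group.

Step 10
Reactants: 12 (2S,3R)-3-[2-(TBS-oxy)ethyl]-2-[(TBDPS-oxy)methyl]-3-methylcyclopentan-1-one
Product: 13 (1R,2S,3R)-3-[2-(TBS-oxy)ethyl]-2-[(TBDPS-oxy)methyl]-3-methyl-1-(propan-2-yl)cyclopentan-1-ol
Conditions: Me2CHMgCl (2 equiv), LaCl3·2LiCl (1 equiv), THF, 0 °C
Reagents that add atoms: isopropylmagnesium chloride, CC(C)[Mg]Cl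
Why: Lanthanum-assisted Grignard 1,2-addition suppresses enolisation and β-hydride reduction, and the nucleophile enters trans to the adjacent CH2OTBDPS group and the ring methyl, so the new hydroxyl is cis to C-6 (C-4 R).

Step 11
Reactants: 13 (1R,2S,3R)-3-[2-(TBS-oxy)ethyl]-2-[(TBDPS-oxy)methyl]-3-methyl-1-(propan-2-yl)cyclopentan-1-ol
Product: 14 (1R,2S,3R)-2-[(TBDPS-oxy)methyl]-3-(2-hydroxyethyl)-3-methyl-1-(propan-2-yl)cyclopentan-1-ol
Conditions: PPTS (0.2 equiv), MeOH, rt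
Reagents that add atoms: none
Why: Mild acid methanolysis removes the primary TBS ether while the far more acid-stable TBDPS ether survives.

Step 12
Reactants: 14 (1R,2S,3R)-2-[(TBDPS-oxy)methyl]-3-(2-hydroxyethyl)-3-methyl-1-(propan-2-yl)cyclopentan-1-ol
Product: 15 2-[(1R,2S,3R)-2-[(TBDPS-oxy)methyl]-3-hydroxy-1-methyl-3-(propan-2-yl)cyclopentyl]acetaldehyde
Conditions: Dess–Martin periodinane, CH2Cl2, 0 °C to rt
Reagents that add atoms: none
Why: Dess–Martin oxidation converts the primary alcohol to the aldehyde and cannot touch the tertiary alcohol, which is trans to this side chain and so cannot form a lactol.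

Step 13
Reactants: 15 2-[(1R,2S,3R)-2-[(TBDPS-oxy)methyl]-3-hydroxy-1-methyl-3-(propan-2-yl)cyclopentyl]acetaldehyde
Product: 16 (1R,2S,3R)-2-[(TBDPS-oxy)methyl]-3-methyl-1-(propan-2-yl)-3-(prop-2-en-1-yl)cyclopentan-1-ol
Conditions: Ph3PCH3Br (3 equiv), KOtBu (2.8 equiv), THF, 0 °C to rt
Reagents that add atoms: methyltriphenylphosphonium bromide, [Br-].C[P+](c1ccccc1)(c1ccccc1)c1ccccc1
Why: Wittig methylenation turns the CH2CHO arm into the allyl group (C-10, C-9) needed for ring closure, and excess ylide tolerates the free tertiary hydroxyl.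

Step 14
Reactants: 16 (1R,2S,3R)-2-[(TBDPS-oxy)methyl]-3-methyl-1-(propan-2-yl)-3-(prop-2-en-1-yl)cyclopentan-1-ol
Product: 17 (1R,2S,3R)-2-(hydroxymethyl)-3-methyl-1-(propan-2-yl)-3-(prop-2-en-1-yl)cyclopentan-1-ol
Conditions: TBAF, THF, rt
Reagents that add atoms: none
Why: Fluoride cleaves the TBDPS ether and frees the C-6 hydroxyl.

Step 15
Reactants: 17 (1R,2S,3R)-2-(hydroxymethyl)-3-methyl-1-(propan-2-yl)-3-(prop-2-en-1-yl)cyclopentan-1-ol
Product: 18 (1R,2R,5R)-2-hydroxy-5-methyl-2-(propan-2-yl)-5-(prop-2-en-1-yl)cyclopentane-1-carbaldehyde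
Conditions: Dess–Martin periodinane, CH2Cl2, 0 °C; used crude
Reagents that add atoms: none
Why: Dess–Martin oxidation of the only oxidisable alcohol gives the β-hydroxy aldehyde, whose C-5 configuration (formyl cis to OH and methyl, trans to isopropyl and allyl) is also the thermodynamically preferred one.

Step 16
Reactants: 19 2-methylidenepropane-1,3-diol
Product: 20 2-[(TBS-oxy)methyl]prop-2-en-1-ol
Conditions: 19 (3 equiv), TBSCl (1 equiv), imidazole, THF, 0 °C
Reagents that add atoms: tert-butyl(chloro)dimethylsilane, CC(C)(C)[Si](C)(C)Cl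
Why: Statistical monosilylation of the symmetric diol, used in excess, gives the mono-ether cleanly.

Step 17
Reactants: 20 2-[(TBS-oxy)methyl]prop-2-en-1-ol
Product: 21 {[2-(bromomethyl)prop-2-en-1-yl]oxy}(tert-butyl)dimethylsilane
Conditions: CBr4, PPh3, CH2Cl2, 0 °C
Reagents that add atoms: tetrabromomethane, BrC(Br)(Br)Br
Why: Appel bromination converts the allylic alcohol to the allylic bromide under neutral conditions that spare the silyl ether.

Step 18
Reactants: 18 (1R,2R,5R)-2-hydroxy-5-methyl-2-(propan-2-yl)-5-(prop-2-en-1-yl)cyclopentane-1-carbaldehyde; 21 {[2-(bromomethyl)prop-2-en-1-yl]oxy}(tert-butyl)dimethylsilane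
Product: 22 (1R,2S,3R)-2-{(1S)-1-hydroxy-3-[(TBS-oxy)methyl]but-3-en-1-yl}-3-methyl-1-(propan-2-yl)-3-(prop-2-en-1-yl)cyclopentan-1-ol
Conditions: indium powder (1.5 equiv), 21 (2 equiv), THF–H2O (3:1), rt
Reagents that add atoms: none
Why: Barbier-type carbonyl allylation forms the C-6–C-7 bond and joins the two fragments; the indium chelate between the aldehyde and the β-hydroxyl locks the carbonyl so that the allyl group adds anti to the quaternary C-1 (also the Felkin–Anh sense), giving the (S)-carbinol.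

Step 19
Reactants: 22 (1R,2S,3R)-2-{(1S)-1-hydroxy-3-[(TBS-oxy)methyl]but-3-en-1-yl}-3-methyl-1-(propan-2-yl)-3-(prop-2-en-1-yl)cyclopentan-1-ol
Product: 23 (3R,3aS,4S,8aR)-6-[(TBS-oxy)methyl]-8a-methyl-3-(propan-2-yl)-1,2,3,3a,4,5,8,8a-octahydroazulene-3,4-diol
Conditions: second-generation Grubbs catalyst (5 mol%), CH2Cl2 (5 mM), 40 °C
Reagents that add atoms: none
Why: Ring-closing metathesis between the allyl group and the 1,1-disubstituted alkene closes the seven-membered ring as the trisubstituted C-8=C-9 alkene, with the trans ring fusion already fixed by the trans side chains.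

Step 20
Reactants: 24 4-hydroxybenzoic acid
Product: 26 4-(TBS-oxy)benzoic acid, via bis-silylated ester 25 (not isolated)
Conditions: TBSCl (2.2 equiv), imidazole, DMF, rt; then AcOH–THF–H2O (3:1:1), rt
Reagents that add atoms: tert-butyl(chloro)dimethylsilane, CC(C)(C)[Si](C)(C)Cl
Why: Bis-silylation followed by selective hydrolysis of the labile silyl ester leaves the aryl silyl ether in place.

Step 21
Reactants: 23 (3R,3aS,4S,8aR)-6-[(TBS-oxy)methyl]-8a-methyl-3-(propan-2-yl)-1,2,3,3a,4,5,8,8a-octahydroazulene-3,4-diol; 26 4-(TBS-oxy)benzoic acid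
Product: 28 (3R,3aS,4S,8aR)-3-hydroxy-8a-methyl-3-(propan-2-yl)-6-[(TBS-oxy)methyl]-1,2,3,3a,4,5,8,8a-octahydroazulen-4-yl 4-(TBS-oxy)benzoate, via O-acylisourea 27 (not isolated)
Conditions: 26 (1.5 equiv), DCC (1.6 equiv), DMAP (0.3 equiv), CH2Cl2, 0 °C to rt
Reagents that add atoms: none
Why: Steglich esterification acylates the secondary C-6 hydroxyl with retention, and the tertiary C-4 hydroxyl is too hindered to react.

Step 22
Reactants: 28 (3R,3aS,4S,8aR)-3-hydroxy-8a-methyl-3-(propan-2-yl)-6-[(TBS-oxy)methyl]-1,2,3,3a,4,5,8,8a-octahydroazulen-4-yl 4-(TBS-oxy)benzoate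
Product: 29 (3R,3aS,4S,8aR)-3-hydroxy-6-(hydroxymethyl)-8a-methyl-3-(propan-2-yl)-1,2,3,3a,4,5,8,8a-octahydroazulen-4-yl 4-hydroxybenzoate
Conditions: TBAF (3 equiv), AcOH (3 equiv), THF, 0 °C to rt
Reagents that add atoms: none
Why: Acetic-acid-buffered fluoride removes the aryl and the primary allylic silyl ethers without cleaving or migrating the benzoate.

Step 23
Reactants: 29 (3R,3aS,4S,8aR)-3-hydroxy-6-(hydroxymethyl)-8a-methyl-3-(propan-2-yl)-1,2,3,3a,4,5,8,8a-octahydroazulen-4-yl 4-hydroxybenzoate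
Product: 30 (3R,3aS,4S,8aR)-6-formyl-3-hydroxy-8a-methyl-3-(propan-2-yl)-1,2,3,3a,4,5,8,8a-octahydroazulen-4-yl 4-hydroxybenzoate
Conditions: activated MnO2 (15 equiv), CH2Cl2, rt
Reagents that add atoms: none
Why: MnO2 oxidises only the primary allylic alcohol, giving the conjugated aldehyde while the tertiary alcohol, phenol and ester are left alone.

**Compound list**
1 | (S)-(−)-β-citronellol, (3S)-3,7-dimethyloct-6-en-1-ol | C[C@@H](CCC=C(C)C)CCO | starting material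
2 | tert-butyl{[(3S)-3,7-dimethyloct-6-en-1-yl]oxy}dimethylsilane | C[C@@H](CCC=C(C)C)CCO[Si](C)(C)C(C)(C)C | intermediate
3 | 3-[(3S)-5-(TBS-oxy)-3-methylpentyl]-5,5-dimethyl-1,2,4-trioxolane (secondary ozonide, mixture at the ring carbon) | C[C@@H](CCC1OOC(C)(C)O1)CCO[Si](C)(C)C(C)(C)C | intermediate (not isolated)
4 | (4S)-6-(TBS-oxy)-4-methylhexanal | C[C@@H](CCC=O)CCO[Si](C)(C)C(C)(C)C | intermediate
5 | ethyl diazoacetate | CCOC(=O)C=[N+]=[N-] | starting material
6 | ethyl (6S)-8-(TBS-oxy)-6-methyl-3-oxooctanoate | C[C@@H](CCC(=O)CC(=O)OCC)CCO[Si](C)(C)C(C)(C)C | intermediate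
7 | ethyl (6S)-8-(TBS-oxy)-2-diazo-6-methyl-3-oxooctanoate | C[C@@H](CCC(=O)C(=[N+]=[N-])C(=O)OCC)CCO[Si](C)(C)C(C)(C)C | intermediate
8 | ethyl (2R)-2-[2-(TBS-oxy)ethyl]-2-methyl-5-oxocyclopentane-1-carboxylate (epimers at ring C-1) | CCOC(=O)C1C(=O)CC[C@]1(C)CCO[Si](C)(C)C(C)(C)C | intermediate
9 | ethyl (1R,2R,5R)-2-[2-(TBS-oxy)ethyl]-5-hydroxy-2-methylcyclopentane-1-carboxylate | O[C@@H]1CC[C@](C)(CCO[Si](C)(C)C(C)(C)C)[C@H]1C(=O)OCC | intermediate
10 | (1R,2S,3R)-3-[2-(TBS-oxy)ethyl]-2-(hydroxymethyl)-3-methylcyclopentan-1-ol | O[C@@H]1CC[C@](C)(CCO[Si](C)(C)C(C)(C)C)[C@H]1CO | intermediate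
11 | (1R,2S,3R)-3-[2-(TBS-oxy)ethyl]-2-[(TBDPS-oxy)methyl]-3-methylcyclopentan-1-ol | O[C@@H]1CC[C@](C)(CCO[Si](C)(C)C(C)(C)C)[C@H]1CO[Si](c2ccccc2)(c2ccccc2)C(C)(C)C | intermediate
12 | (2S,3R)-3-[2-(TBS-oxy)ethyl]-2-[(TBDPS-oxy)methyl]-3-methylcyclopentan-1-one | O=C1CC[C@](C)(CCO[Si](C)(C)C(C)(C)C)[C@H]1CO[Si](c2ccccc2)(c2ccccc2)C(C)(C)C | intermediate
13 | (1R,2S,3R)-3-[2-(TBS-oxy)ethyl]-2-[(TBDPS-oxy)methyl]-3-methyl-1-(propan-2-yl)cyclopentan-1-ol | CC(C)[C@]1(O)CC[C@](C)(CCO[Si](C)(C)C(C)(C)C)[C@H]1CO[Si](c2ccccc2)(c2ccccc2)C(C)(C)C | intermediate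
14 | (1R,2S,3R)-2-[(TBDPS-oxy)methyl]-3-(2-hydroxyethyl)-3-methyl-1-(propan-2-yl)cyclopentan-1-ol | CC(C)[C@]1(O)CC[C@](C)(CCO)[C@H]1CO[Si](c2ccccc2)(c2ccccc2)C(C)(C)C | intermediate
15 | 2-[(1R,2S,3R)-2-[(TBDPS-oxy)methyl]-3-hydroxy-1-methyl-3-(propan-2-yl)cyclopentyl]acetaldehyde | CC(C)[C@]1(O)CC[C@](C)(CC=O)[C@H]1CO[Si](c2ccccc2)(c2ccccc2)C(C)(C)C | intermediate
16 | (1R,2S,3R)-2-[(TBDPS-oxy)methyl]-3-methyl-1-(propan-2-yl)-3-(prop-2-en-1-yl)cyclopentan-1-ol | CC(C)[C@]1(O)CC[C@](C)(CC=C)[C@H]1CO[Si](c2ccccc2)(c2ccccc2)C(C)(C)C | intermediate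
17 | (1R,2S,3R)-2-(hydroxymethyl)-3-methyl-1-(propan-2-yl)-3-(prop-2-en-1-yl)cyclopentan-1-ol | CC(C)[C@]1(O)CC[C@](C)(CC=C)[C@H]1CO | intermediate
18 | (1R,2R,5R)-2-hydroxy-5-methyl-2-(propan-2-yl)-5-(prop-2-en-1-yl)cyclopentane-1-carbaldehyde | CC(C)[C@]1(O)CC[C@](C)(CC=C)[C@H]1C=O | intermediate
19 | 2-methylidenepropane-1,3-diol | C=C(CO)CO | starting material
20 | 2-[(TBS-oxy)methyl]prop-2-en-1-ol | C=C(CO)CO[Si](C)(C)C(C)(C)C | intermediate
21 | {[2-(bromomethyl)prop-2-en-1-yl]oxy}(tert-butyl)dimethylsilane | C=C(CBr)CO[Si](C)(C)C(C)(C)C | intermediate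
22 | (1R,2S,3R)-2-{(1S)-1-hydroxy-3-[(TBS-oxy)methyl]but-3-en-1-yl}-3-methyl-1-(propan-2-yl)-3-(prop-2-en-1-yl)cyclopentan-1-ol | CC(C)[C@]1(O)CC[C@](C)(CC=C)[C@H]1[C@@H](O)CC(=C)CO[Si](C)(C)C(C)(C)C | intermediate
23 | (3R,3aS,4S,8aR)-6-[(TBS-oxy)methyl]-8a-methyl-3-(propan-2-yl)-1,2,3,3a,4,5,8,8a-octahydroazulene-3,4-diol | CC(C)[C@]1(O)CC[C@]2(C)CC=C(CO[Si](C)(C)C(C)(C)C)C[C@H](O)[C@H]21 | intermediate
24 | 4-hydroxybenzoic acid | OC(=O)c1ccc(O)cc1 | starting material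
25 | tert-butyldimethylsilyl 4-(TBS-oxy)benzoate | CC(C)(C)[Si](C)(C)OC(=O)c1ccc(O[Si](C)(C)C(C)(C)C)cc1 | intermediate (not isolated)
26 | 4-(TBS-oxy)benzoic acid | CC(C)(C)[Si](C)(C)Oc1ccc(cc1)C(O)=O | intermediate
27 | O-acylisourea from 26 and DCC, N,N'-dicyclohexylcarbamimidic 4-(TBS-oxy)benzoic anhydride | CC(C)(C)[Si](C)(C)Oc1ccc(cc1)C(=O)OC(=NC2CCCCC2)NC2CCCCC2 | intermediate (not isolated)
28 | (3R,3aS,4S,8aR)-3-hydroxy-8a-methyl-3-(propan-2-yl)-6-[(TBS-oxy)methyl]-1,2,3,3a,4,5,8,8a-octahydroazulen-4-yl 4-(TBS-oxy)benzoate | CC(C)[C@]1(O)CC[C@]2(C)CC=C(CO[Si](C)(C)C(C)(C)C)C[C@H](OC(=O)c3ccc(O[Si](C)(C)C(C)(C)C)cc3)[C@H]21 | intermediate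
29 | (3R,3aS,4S,8aR)-3-hydroxy-6-(hydroxymethyl)-8a-methyl-3-(propan-2-yl)-1,2,3,3a,4,5,8,8a-octahydroazulen-4-yl 4-hydroxybenzoate | CC(C)[C@]1(O)CC[C@]2(C)CC=C(CO)C[C@H](OC(=O)c3ccc(O)cc3)[C@H]21 | intermediate
30 | (3R,3aS,4S,8aR)-6-formyl-3-hydroxy-8a-methyl-3-(propan-2-yl)-1,2,3,3a,4,5,8,8a-octahydroazulen-4-yl 4-hydroxybenzoate (CNP0267880.1) | CC(C)[C@]1(O)CC[C@]2(C)CC=C(C=O)C[C@H](OC(=O)c3ccc(O)cc3)[C@H]21 | target

**Step count**
Total: 23 steps. Longest linear sequence: 20 steps (1 to 30 through steps 1–15, 18, 19, 21, 22, 23). Side branches: 19 to 21 (2 steps) and 24 to 26 (1 step).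

**Steps most likely to fail, with fallbacks**

Step 6 (catalyst control at C-5 next to a quaternary centre may be slow or incomplete). The fallback sets out from 8 and comes back at 12, and replaces catalyst control by chelation control with recycling. Zn(BH4)2 in Et2O at 0 °C reduces 8 through its zinc chelate to the two cis hydroxy esters, ethyl (1R,2R,5S)-2-[2-(TBS-oxy)ethyl]-5-hydroxy-2-methylcyclopentane-1-carboxylate F1 (ester cis to the ring methyl) and ethyl (1S,2R,5R)-2-[2-(TBS-oxy)ethyl]-5-hydroxy-2-methylcyclopentane-1-carboxylate F2, which are separated on silica. F2 is oxidised back to 8 with Dess–Martin periodinane and recycled. F1 goes through the same three operations as 9: LiAlH4 gives (1S,2S,3R)-3-[2-(TBS-oxy)ethyl]-2-(hydroxymethyl)-3-methylcyclopentan-1-ol F3, TBDPSCl and imidazole give (1S,2S,3R)-3-[2-(TBS-oxy)ethyl]-2-[(TBDPS-oxy)methyl]-3-methylcyclopentan-1-ol F4, and Dess–Martin oxidation erases the carbinol centre and delivers 12.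

Step 10 (a branched Grignard reagent on a hindered, enolisable ketone can reduce or enolise it). The fallback sets out from 12 and comes back at 13. The smaller, non-reducing CH2=C(CH3)MgBr is added with LaCl3·2LiCl in THF at 0 °C, with the same facial preference, to give (1S,2S,3R)-3-[2-(TBS-oxy)ethyl]-2-[(TBDPS-oxy)methyl]-3-methyl-1-(prop-1-en-2-yl)cyclopentan-1-ol F5. Its isopropenyl group is then hydrogenated (H2, PtO2, EtOAc) to 13; no other alkene is present at this stage.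

Step 18 (the C-6 selectivity rests on chelation and may be low or reversed). The fallback sets out from 18 and comes back at 28, and makes the end of the route stereoconvergent. The epimer (1R,2S,3R)-2-{(1R)-1-hydroxy-3-[(TBS-oxy)methyl]but-3-en-1-yl}-3-methyl-1-(propan-2-yl)-3-(prop-2-en-1-yl)cyclopentan-1-ol F6 is separated and cyclised with the second-generation Grubbs catalyst as in step 19 to (3R,3aS,4R,8aR)-6-[(TBS-oxy)methyl]-8a-methyl-3-(propan-2-yl)-1,2,3,3a,4,5,8,8a-octahydroazulene-3,4-diol F7. F7 is esterified with 26 under Mitsunobu conditions (PPh3, DIAD, toluene, 0 °C to rt), which inverts C-6 and gives 28. The (S)-alcohol 23 is thus esterified with retention and the (R)-alcohol with inversion.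

**Further compounds**
F1 | step 6 | ethyl (1R,2R,5S)-2-[2-(TBS-oxy)ethyl]-5-hydroxy-2-methylcyclopentane-1-carboxylate | O[C@H]1CC[C@](C)(CCO[Si](C)(C)C(C)(C)C)[C@H]1C(=O)OCC
F2 | step 6 | ethyl (1S,2R,5R)-2-[2-(TBS-oxy)ethyl]-5-hydroxy-2-methylcyclopentane-1-carboxylate | O[C@@H]1CC[C@](C)(CCO[Si](C)(C)C(C)(C)C)[C@@H]1C(=O)OCC
F3 | step 6 | (1S,2S,3R)-3-[2-(TBS-oxy)ethyl]-2-(hydroxymethyl)-3-methylcyclopentan-1-ol | O[C@H]1CC[C@](C)(CCO[Si](C)(C)C(C)(C)C)[C@H]1CO
F4 | step 6 | (1S,2S,3R)-3-[2-(TBS-oxy)ethyl]-2-[(TBDPS-oxy)methyl]-3-methylcyclopentan-1-ol | O[C@H]1CC[C@](C)(CCO[Si](C)(C)C(C)(C)C)[C@H]1CO[Si](c2ccccc2)(c2ccccc2)C(C)(C)C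
F5 | step 10 | (1S,2S,3R)-3-[2-(TBS-oxy)ethyl]-2-[(TBDPS-oxy)methyl]-3-methyl-1-(prop-1-en-2-yl)cyclopentan-1-ol | CC(=C)[C@]1(O)CC[C@](C)(CCO[Si](C)(C)C(C)(C)C)[C@H]1CO[Si](c2ccccc2)(c2ccccc2)C(C)(C)C
F6 | step 18 | (1R,2S,3R)-2-{(1R)-1-hydroxy-3-[(TBS-oxy)methyl]but-3-en-1-yl}-3-methyl-1-(propan-2-yl)-3-(prop-2-en-1-yl)cyclopentan-1-ol | CC(C)[C@]1(O)CC[C@](C)(CC=C)[C@H]1[C@H](O)CC(=C)CO[Si](C)(C)C(C)(C)C
F7 | step 18 | (3R,3aS,4R,8aR)-6-[(TBS-oxy)methyl]-8a-methyl-3-(propan-2-yl)-1,2,3,3a,4,5,8,8a-octahydroazulene-3,4-diol | CC(C)[C@]1(O)CC[C@]2(C)CC=C(CO[Si](C)(C)C(C)(C)C)C[C@@H](O)[C@H]21
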